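**Retrosynthetic overview**
1. The last bond is C7'=C8' (Wittig) between ε‑end C10 aldehyde 8, which already carries the palmitate, and C30 phosphonium salt 20, which carries the myristate; 20 comes from β‑end C10 phosphonium salt 15 and crocetindial 16 (C10 + C20 + C10).
2. Aldehyde 8 comes from vinyl epoxide 7 by ring contraction: the six‑membered ε ring C1'–C6' is made from the seven‑membered carbocycle C1'–C2'–C3'–C4'–C5'–C6'–C7' by a 1,2‑shift of C1' from C7' to C6', and C7' leaves the ring as the formyl carbon.
3. Enabling feature: C6' is an allylic methine (cation‑stabilising C4'=C5') lying between the quaternary carbon C1'(CH3)2, a good migrating group, and the exocyclic sp2 carbon C7'. Read backwards, C7' can be placed inside the ring between C6' and C1', and the resulting C10 cycloheptadiene skeleton (ring plus three methyls) is that of (+)‑3‑carene after opening of its cyclopropane bond.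
4. Ring order: carene bicycle → seven‑membered dienone 3 (step 2) → ε cyclohexene (step 6); the β ring is taken intact from (4R,6R)‑actinol 9.
5. Stereocentres: C6' by inversion of a Jacobsen epoxide carbon, C3' by CBS reduction, C3 from actinol; both fatty esters are in place before the fragments are joined.

Key step: step 6

Remark: primed locants are carotenoid numbers of the ε end (C7' is the first chain carbon); (+)‑3‑carene, (4R,6R)‑actinol, crocetindial, the two acid chlorides and (tributylstannyl)methanol are taken as catalogue compounds.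

**Step 1**
Reactants: 1 (+)-3-carene
Product: 2 car-3-en-5-one [(1R,6S)-4,7,7-trimethylbicyclo[4.1.0]hept-3-en-2-one]
Conditions: t-BuOOH (5 equiv), Cr(CO)6 (cat.), MeCN, reflux
Reagents that add atoms: tert-butyl hydroperoxide, CC(C)(C)OO
Why: Chromium-catalysed allylic C–H oxidation with t-BuOOH, in which the allylic methylene next to the unsubstituted alkene carbon (C-5) should be oxidised to give the β-methyl enone; no stereocentre is made and those of carene are not needed later.

**Step 2**
Reactants: 2 car-3-en-5-one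
Product: 3 3,6,6-trimethylcyclohepta-2,4-dien-1-one
Conditions: t-BuOK (0.2 equiv), t-BuOH/THF, 50 °C
Reagents that add atoms: none
Why: Base-catalysed carenone → cycloheptadienone isomerisation (the reaction type that turns carenone into eucarvone), in which γ-deprotonation at C-2 gives a norcaradiene-type dienolate, 6π-electrocyclic opening of the cyclopropane bond C1–C6 follows, and α-protonation should deliver the conjugated, achiral seven-membered dienone.

**Step 3**
Reactants: 3 3,6,6-trimethylcyclohepta-2,4-dien-1-one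
Product: 4 (1S,7R)-2,6,6-trimethyl-8-oxabicyclo[5.1.0]oct-2-en-4-one
Conditions: (S,S)-Jacobsen Mn(salen)Cl (5 mol %), aq. NaOCl (pH 11.3), 4-phenylpyridine N-oxide (0.2 equiv), CH2Cl2, 0 °C
Reagents that add atoms: sodium hypochlorite, [Na+].[O-]Cl
Why: Jacobsen–Katsuki epoxidation, in which the electrophilic Mn-oxo species should react at the cis-disubstituted γ,δ-alkene (conjugated and flanked by CMe2, as in 2,2-dimethylchromene) and not at the electron-poor α,β-alkene, the (S,S)-catalyst setting both epoxide carbons with the sense assigned by analogy with indene and chromene substrates.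

**Step 4**
Reactants: 4 (1S,7R)-2,6,6-trimethyl-8-oxabicyclo[5.1.0]oct-2-en-4-one
Product: 5 (1S,4R,7R)-2,6,6-trimethyl-8-oxabicyclo[5.1.0]oct-2-en-4-ol
Conditions: (S)-Me-CBS (0.2 equiv), catecholborane (1.5 equiv), toluene, −78 °C; MeOH, then aq. NaHCO3
Reagents that add atoms: none
Why: CBS (oxazaborolidine) 1,2-reduction in which the alkenyl arm acts as the large and the CH2 arm as the small carbonyl substituent, so that the (S)-catalyst should give the (4R)-alcohol under reagent control, i.e. OH trans to the epoxide oxygen, while catecholborane at low temperature leaves epoxide and alkene alone.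

**Step 5**
Reactants: 5 (1S,4R,7R)-2,6,6-trimethyl-8-oxabicyclo[5.1.0]oct-2-en-4-ol, 6 palmitoyl chloride
Product: 7 (1S,4R,7R)-2,6,6-trimethyl-8-oxabicyclo[5.1.0]oct-2-en-4-yl hexadecanoate
Conditions: pyridine (2 equiv), DMAP (cat.), CH2Cl2, 0 °C
Reagents that add atoms: none
Why: DMAP-catalysed O-acylation of a secondary allylic alcohol, which installs the final C16 ester before the Lewis-acid step with retention at C-4 because no bond to the stereocentre is broken.

**Step 6**
Reactants: 7 (1S,4R,7R)-2,6,6-trimethyl-8-oxabicyclo[5.1.0]oct-2-en-4-yl hexadecanoate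
Product: 8 (1R,4R)-4-formyl-3,5,5-trimethylcyclohex-2-en-1-yl hexadecanoate [(3'R,6'R)-3'-palmitoyloxy-α-cyclocitral]
Conditions: MABR [methylaluminium bis(4-bromo-2,6-di-tert-butylphenoxide)] (0.2 equiv), CH2Cl2, −78 → −40 °C; pH 7 buffer
Reagents that add atoms: none
Why: Meinwald-type semipinacol rearrangement: the bulky aluminium phenoxide binds the epoxide oxygen, the allylic C6'–O bond (assisted by C4'=C5') lengthens, and the ring bond C7'–C1' migrates from C7' to C6' on the face opposite the departing oxygen while C7'=O forms. The closest known reaction types are the Lewis-acid ring contraction of cycloalkene oxides to cycloalkanecarbaldehydes by alkyl shift and the stereospecific Lewis-acid rearrangement of vinyl epoxides to β,γ-unsaturated aldehydes. The six-membered ε ring C1'–C6' is closed by this 1,2-shift, i.e. by contraction of the seven-membered carbocycle with extrusion of C7' as the formyl carbon. C6' is set by inversion of the epoxide carbon (chirality transfer from the Jacobsen epoxide) and C3' is untouched, so the trans epoxide/ester relation of 7 should become the (3'R,6'R) trans relation of 8. The step needs alkyl over hydride migration and no scrambling through a free allyl cation: the bulky Al–O group and the ring pucker place the quaternary C1', not H-7', antiperiplanar to the breaking bond, and the electron-withdrawing ester at C3' keeps positive charge at C6' and away from C4'. The C4'=C5' bond should stay out of conjugation because no base is present and the reaction is quenched cold.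

**Step 7**
Reactants: 9 (4R,6R)-actinol [(4R,6R)-4-hydroxy-2,2,6-trimethylcyclohexanone], 10 myristoyl chloride
Product: 11 (4R,6R)-4-(tetradecanoyloxy)-2,2,6-trimethylcyclohexanone
Conditions: pyridine (2 equiv), DMAP (cat.), CH2Cl2, 0 °C → rt
Reagents that add atoms: none
Why: DMAP-catalysed O-acylation, which puts the final C14 ester on the future C3 oxygen with its configuration (from the chiral pool) unchanged.

**Step 8**
Reactants: 11 (4R,6R)-4-(tetradecanoyloxy)-2,2,6-trimethylcyclohexanone
Product: 12 (4R)-4-(tetradecanoyloxy)-2,6,6-trimethylcyclohex-1-en-1-yl trifluoromethanesulfonate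
Conditions: Tf2O (1.3 equiv), 2,6-di-tert-butyl-4-methylpyridine (1.5 equiv), CH2Cl2, 0 °C → rt
Reagents that add atoms: trifluoromethanesulfonic anhydride, O=S(=O)(OS(=O)(=O)C(F)(F)F)C(F)(F)F
Why: Enol triflate formation under non-basic conditions, in which the ketone can enolise only towards C-6 so that a single tetrasubstituted triflate should form, the C-6 stereocentre being erased on purpose and the ester untouched.

**Step 9**
Reactants: 12 (4R)-4-(tetradecanoyloxy)-2,6,6-trimethylcyclohex-1-en-1-yl trifluoromethanesulfonate, 13 (tributylstannyl)methanol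
Product: 14 [(4R)-4-(tetradecanoyloxy)-2,6,6-trimethylcyclohex-1-en-1-yl]methanol
Conditions: Pd(PPh3)4 (5 mol %), LiCl (3 equiv), 1,4-dioxane, 100 °C
Reagents that add atoms: none
Why: Stille (Migita–Kosugi–Stille) hydroxymethylation of an enol triflate, in which chloride assists transmetalation of the vinyl-palladium triflate and the neutral conditions tolerate the ester.

**Step 10**
Reactants: 14 [(4R)-4-(tetradecanoyloxy)-2,6,6-trimethylcyclohex-1-en-1-yl]methanol
Product: 15 {[(4R)-4-(tetradecanoyloxy)-2,6,6-trimethylcyclohex-1-en-1-yl]methyl}triphenylphosphonium bromide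
Conditions: PPh3·HBr (1.05 equiv), CH2Cl2, rt
Reagents that add atoms: triphenylphosphine hydrobromide, [Br-].c1ccc(cc1)[PH+](c1ccccc1)c1ccccc1
Why: Conversion of an allylic alcohol into the allylic phosphonium salt with PPh3·HBr (allyl cation captured at the primary terminus, as for β-cyclogeraniol), run in an aprotic solvent to protect the ester.

**Step 11**
Reactants: 15 {[(4R)-4-(tetradecanoyloxy)-2,6,6-trimethylcyclohex-1-en-1-yl]methyl}triphenylphosphonium bromide, 16 crocetindial
Product: 18 (3R)-3-(tetradecanoyloxy)-8'-apo-β-caroten-8'-al, via β-end C10 ylide 17 (not isolated)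
Conditions: NaHMDS (1.0 equiv), THF, −78 °C; add to 16 (3 equiv), CH2Cl2/THF, −78 °C → rt; then I2 (cat.), CH2Cl2, rt
Reagents that add atoms: none
Why: Wittig olefination in the C10 + C20 mode, in which the ylide is added to an excess of the symmetrical dialdehyde so that one formyl group reacts, and the new C7=C8 bond should be brought to E by iodine-catalysed equilibration because the 7Z isomer is strained by the ring methyls.

**Step 12**
Reactants: 18 (3R)-3-(tetradecanoyloxy)-8'-apo-β-caroten-8'-al
Product: 19 (3R)-3-(tetradecanoyloxy)-8'-apo-β-caroten-8'-ol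
Conditions: NaBH4, THF/EtOH, 0 °C
Reagents that add atoms: none
Why: Chemoselective borohydride reduction of the conjugated aldehyde, to which the ester and the polyene are inert.

**Step 13**
Reactants: 19 (3R)-3-(tetradecanoyloxy)-8'-apo-β-caroten-8'-ol
Product: 20 [(3R)-3-(tetradecanoyloxy)-8'-apo-β-caroten-8'-yl]triphenylphosphonium bromide
Conditions: PPh3·HBr (1.05 equiv), CH2Cl2, 0 °C → rt
Reagents that add atoms: triphenylphosphine hydrobromide, [Br-].c1ccc(cc1)[PH+](c1ccccc1)c1ccccc1
Why: Conversion of a polyenyl allylic alcohol into the terminal phosphonium salt with PPh3·HBr (the reaction type used for retinyl phosphonium salts), the delocalised cation being captured at C8' so that full conjugation is kept.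

**Step 14**
Reactants: 20 [(3R)-3-(tetradecanoyloxy)-8'-apo-β-caroten-8'-yl]triphenylphosphonium bromide, 8 (1R,4R)-4-formyl-3,5,5-trimethylcyclohex-2-en-1-yl hexadecanoate
Product: 22 (3R,3'R,6'R)-lutein 3-O-myristate 3'-O-palmitate, via C30 ylide 21 (not isolated)
Conditions: NaHMDS (1.0 equiv), THF, −78 °C; add 8, −78 → 0 °C; then I2 (cat.), CH2Cl2, rt, ambient light
Reagents that add atoms: none
Why: Wittig olefination forming C7'=C8', in which the ylide is made with one equivalent of a non-nucleophilic base and meets the aldehyde cold so that addition to the formyl group should outrun enolisation at C6', the E/Z mixture at the new disubstituted bond being equilibrated to all-E with catalytic iodine; no stereocentre is formed or touched.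

**Compound list**
1 | (+)-3-carene, (1S,6R)-3,7,7-trimethylbicyclo[4.1.0]hept-3-ene | CC1=CC[C@@H]2[C@H](C1)C2(C)C | starting material
2 | car-3-en-5-one, (1R,6S)-4,7,7-trimethylbicyclo[4.1.0]hept-3-en-2-one | CC1=CC(=O)[C@@H]2[C@H](C1)C2(C)C | intermediate
3 | 3,6,6-trimethylcyclohepta-2,4-dien-1-one (achiral) | CC1=CC(=O)CC(C)(C)C=C1 | intermediate
4 | (1S,7R)-2,6,6-trimethyl-8-oxabicyclo[5.1.0]oct-2-en-4-one | CC1=CC(=O)CC(C)(C)[C@H]2O[C@@H]12 | intermediate
5 | (1S,4R,7R)-2,6,6-trimethyl-8-oxabicyclo[5.1.0]oct-2-en-4-ol (OH trans to epoxide O) | CC1=C[C@H](O)CC(C)(C)[C@H]2O[C@@H]12 | intermediate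
6 | palmitoyl chloride (hexadecanoyl chloride) | CCCCCCCCCCCCCCCC(=O)Cl | starting material
7 | (1S,4R,7R)-2,6,6-trimethyl-8-oxabicyclo[5.1.0]oct-2-en-4-yl hexadecanoate | CC1=C[C@H](OC(=O)CCCCCCCCCCCCCCC)CC(C)(C)[C@H]2O[C@@H]12 | intermediate
8 | (1R,4R)-4-formyl-3,5,5-trimethylcyclohex-2-en-1-yl hexadecanoate | CCCCCCCCCCCCCCCC(=O)O[C@H]1C=C(C)[C@H](C=O)C(C)(C)C1 | intermediate
9 | (4R,6R)-actinol, (4R,6R)-4-hydroxy-2,2,6-trimethylcyclohexanone | O[C@H]1CC(C)(C)C(=O)[C@H](C)C1 | starting material
10 | myristoyl chloride (tetradecanoyl chloride) | CCCCCCCCCCCCCC(=O)Cl | starting material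
11 | (4R,6R)-4-(tetradecanoyloxy)-2,2,6-trimethylcyclohexanone | CCCCCCCCCCCCCC(=O)O[C@H]1CC(C)(C)C(=O)[C@H](C)C1 | intermediate
12 | (4R)-4-(tetradecanoyloxy)-2,6,6-trimethylcyclohex-1-en-1-yl trifluoromethanesulfonate | CCCCCCCCCCCCCC(=O)O[C@H]1CC(C)(C)C(OS(=O)(=O)C(F)(F)F)=C(C)C1 | intermediate
13 | (tributylstannyl)methanol | CCCC[Sn](CCCC)(CCCC)CO | starting material
14 | [(4R)-4-(tetradecanoyloxy)-2,6,6-trimethylcyclohex-1-en-1-yl]methanol | CCCCCCCCCCCCCC(=O)O[C@H]1CC(C)(C)C(CO)=C(C)C1 | intermediate
15 | {[(4R)-4-(tetradecanoyloxy)-2,6,6-trimethylcyclohex-1-en-1-yl]methyl}triphenylphosphonium bromide | CCCCCCCCCCCCCC(=O)O[C@H]1CC(C)(C)C(C[P+](c2ccccc2)(c2ccccc2)c2ccccc2)=C(C)C1.[Br-] | intermediate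
16 | crocetindial, (2E,4E,6E,8E,10E,12E,14E)-2,6,11,15-tetramethylhexadeca-2,4,6,8,10,12,14-heptaenedial | O=C/C(C)=C/C=C/C(C)=C/C=C/C=C(C)/C=C/C=C(C)/C=O | starting material
17 | β-end C10 ylide (triphenylphosphonium ylide of 15) | CCCCCCCCCCCCCC(=O)O[C@H]1CC(C)(C)C([CH-][P+](c2ccccc2)(c2ccccc2)c2ccccc2)=C(C)C1 | intermediate (not isolated)
18 | (3R)-3-(tetradecanoyloxy)-8'-apo-β-caroten-8'-al (all-E) | O=C/C(C)=C/C=C/C(C)=C/C=C/C=C(C)/C=C/C=C(C)/C=C/C1=C(C)C[C@@H](OC(=O)CCCCCCCCCCCCC)CC1(C)C | intermediate
19 | (3R)-3-(tetradecanoyloxy)-8'-apo-β-caroten-8'-ol (all-E) | OC/C(C)=C/C=C/C(C)=C/C=C/C=C(C)/C=C/C=C(C)/C=C/C1=C(C)C[C@@H](OC(=O)CCCCCCCCCCCCC)CC1(C)C | intermediate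
20 | [(3R)-3-(tetradecanoyloxy)-8'-apo-β-caroten-8'-yl]triphenylphosphonium bromide | [Br-].c1ccccc1[P+](c1ccccc1)(c1ccccc1)C/C(C)=C/C=C/C(C)=C/C=C/C=C(C)/C=C/C=C(C)/C=C/C1=C(C)C[C@@H](OC(=O)CCCCCCCCCCCCC)CC1(C)C | intermediate
21 | C30 ylide (triphenylphosphonium ylide of 20) | c1ccccc1[P+](c1ccccc1)(c1ccccc1)[CH-]/C(C)=C/C=C/C(C)=C/C=C/C=C(C)/C=C/C=C(C)/C=C/C1=C(C)C[C@@H](OC(=O)CCCCCCCCCCCCC)CC1(C)C | intermediate (not isolated)
22 | (3R,3'R,6'R)-lutein 3-O-myristate 3'-O-palmitate, all-E | CCCCCCCCCCCCCCCC(=O)O[C@H]1C=C(C)[C@H](/C=C/C(C)=C/C=C/C(C)=C/C=C/C=C(C)/C=C/C=C(C)/C=C/C2=C(C)C[C@@H](OC(=O)CCCCCCCCCCCCC)CC2(C)C)C(C)(C)C1 | target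

**Totals and risks**
Total step count: 14. Longest linear sequence: 8 steps (steps 7–14, from 9 to 22); the ε branch is 7 steps (steps 1–6 and 14).

Steps most likely to fail:

1. Step 6. What may go wrong: a 1,2-hydride shift from C7' (giving the seven-membered ketone) could compete with the ring-bond shift, or ionisation to a free allyl cation could erase the configuration at C6' and be intercepted by the neighbouring ester. Fallback, setting out from 3 and coming back at 8: the contraction is run stepwise through a trans-bromohydrin, in which only the ring bond can stand antiperiplanar to the leaving group. Because this path inverts C6' twice, the other epoxide face is needed. Dienone 3 is epoxidised with the (R,R)-Jacobsen catalyst to (1R,7S)-2,6,6-trimethyl-8-oxabicyclo[5.1.0]oct-2-en-4-one F1. CBS reduction with the same (S)-catalyst should give the cis-epoxy alcohol (1R,4R,7S)-2,6,6-trimethyl-8-oxabicyclo[5.1.0]oct-2-en-4-ol F2. Acylation with 6 and pyridine gives (1R,4R,7S)-2,6,6-trimethyl-8-oxabicyclo[5.1.0]oct-2-en-4-yl hexadecanoate F3. MgBr2·OEt2 in Et2O at −20 °C should open the epoxide at the allylic carbon with inversion to the bromomagnesium alkoxide of (1R,4S,5S)-4-bromo-5-hydroxy-3,6,6-trimethylcyclohept-2-en-1-yl hexadecanoate F4. Warming to room temperature then triggers the classical semipinacol ring contraction of a trans-2-halocycloalkanol salt, C1' displacing bromide with a second inversion, to give 8.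

2. Step 14. What may go wrong: the basic ylide could enolise 8 at C6' (epimerisation, or migration of the ring double bond into conjugation) faster than it adds to the hindered formyl group, and E-selectivity at the new bond could be poor. Fallback, setting out from 19 and coming back at 22: a Horner–Wadsworth–Emmons union replaces the Wittig one. Alcohol 19 is converted under Appel conditions (CBr4, PPh3, CH2Cl2, −20 °C) into (3R)-3-(tetradecanoyloxy)-8'-apo-β-caroten-8'-yl bromide F5. Sodium diethyl phosphite (Michaelis–Becker, THF, 0 °C) gives diethyl [(3R)-3-(tetradecanoyloxy)-8'-apo-β-caroten-8'-yl]phosphonate F6. Its sodium salt (NaHMDS, THF, −78 °C) is condensed with 8; the smaller, more nucleophilic phosphonate carbanion should add irreversibly and eliminate to the E-alkene 22, a reaction type established for conjugated allylic phosphonates in polyene synthesis.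

3. Step 4. What may go wrong: catalyst control could be weak because the two flanks of the carbonyl (CH= and CH2) differ little in size, so that both C-4 epimers form. Fallback, setting out from 4 and coming back at 7: a Luche reduction (NaBH4, CeCl3·7H2O, MeOH, −78 °C) is followed by stereoconvergent esterification. The (4S)-epimer (1S,4S,7R)-2,6,6-trimethyl-8-oxabicyclo[5.1.0]oct-2-en-4-ol F7 is esterified with inversion under Mitsunobu conditions (palmitic acid, PPh3, DIAD, toluene, 0 °C), and any (4R)-epimer 5 is acylated as in step 5, so that both epimers end as 7.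

**Further compounds**
F1 | step 6 | (1R,7S)-2,6,6-trimethyl-8-oxabicyclo[5.1.0]oct-2-en-4-one | CC1=CC(=O)CC(C)(C)[C@@H]2O[C@H]12
F2 | step 6 | (1R,4R,7S)-2,6,6-trimethyl-8-oxabicyclo[5.1.0]oct-2-en-4-ol | CC1=C[C@H](O)CC(C)(C)[C@@H]2O[C@H]12
F3 | step 6 | (1R,4R,7S)-2,6,6-trimethyl-8-oxabicyclo[5.1.0]oct-2-en-4-yl hexadecanoate | CC1=C[C@H](OC(=O)CCCCCCCCCCCCCCC)CC(C)(C)[C@@H]2O[C@H]12
F4 | step 6 | (1R,4S,5S)-4-bromo-5-hydroxy-3,6,6-trimethylcyclohept-2-en-1-yl hexadecanoate | CC1=C[C@H](OC(=O)CCCCCCCCCCCCCCC)CC(C)(C)[C@H](O)[C@H]1Br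
F5 | step 14 | (3R)-3-(tetradecanoyloxy)-8'-apo-β-caroten-8'-yl bromide | BrC/C(C)=C/C=C/C(C)=C/C=C/C=C(C)/C=C/C=C(C)/C=C/C1=C(C)C[C@@H](OC(=O)CCCCCCCCCCCCC)CC1(C)C
F6 | step 14 | diethyl [(3R)-3-(tetradecanoyloxy)-8'-apo-β-caroten-8'-yl]phosphonate | CCOP(=O)(OCC)C/C(C)=C/C=C/C(C)=C/C=C/C=C(C)/C=C/C=C(C)/C=C/C1=C(C)C[C@@H](OC(=O)CCCCCCCCCCCCC)CC1(C)C
F7 | step 4 | (1S,4S,7R)-2,6,6-trimethyl-8-oxabicyclo[5.1.0]oct-2-en-4-ol | CC1=C[C@@H](O)CC(C)(C)[C@H]2O[C@@H]12
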